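**Plan** (carotenoid numbering; target = (5'S,6E,6'E)-4,5'-retro-β,β-carotene, all chain alkenes E)
- Enabling feature: ring B (C1'–C6') carries the only stereocentre, C5', a CH(CH3) directly beside the exocyclic C6'=C7' alkene. Read backwards, C6'=C7' is the enolate of a C7' aldehyde on C6', and C5'–CH3 is the bond a methyl nucleophile makes at the β-carbon of the C5'=C6' enal.
- Cuts, in retrosynthetic order: C7'–C8' (sp2–sp2) together with C9'–CH3; C15–C15'; C11'=C10'; C5'–CH3 with O-sulfonylation at C7'; C7'–C6' (formyl carbon onto the ring); the C15–O/C4–H pair of retinol.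
- Forward: no ring is formed; ring B comes from 2,2-dimethylcyclohexanone and ring A from retinol. The C15'–C8' linker is built from an enynol, joined to anhydroretinol at C15–C15', and the ring B enol triflate is attached last at C7'–C8'.
- Stereochemistry: C5' from ligand-controlled copper-catalysed methyl addition; C6'=C7' geometry from the enolate. The other alkenes come from all-trans-retinol, syn-hydrozirconation, Horner–Wadsworth–Emmons olefination, Heck coupling and syn-methylalumination.

Key step: step 3

For the copper–ferrocenyl diphosphine catalyst on this enal, the ligand antipode that gives (S) at C5' is the one used; both antipodes are commercial.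
Steps 4–10 are run under argon with exclusion of light.

Step 1
Reactants: 1 2,2-dimethylcyclohexan-1-one
Product: 2 N'-[(1E)-2,2-dimethylcyclohexylidene]-2,4,6-triisopropylbenzenesulfonohydrazide
Conditions: TrisNHNH2, HCl (cat.), MeOH, rt
Reagents that add atoms: 2,4,6-triisopropylbenzenesulfonohydrazide, CC(C)c1cc(C(C)C)c(S(=O)(=O)NN)c(C(C)C)c1
Why: Acid-catalysed hydrazone formation should proceed even with this hindered ketone, and the bulky sulfonyl group should sit anti to the quaternary carbon, the geometry needed for the Shapiro reaction.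

Step 2
Reactants: 2 N'-[(1E)-2,2-dimethylcyclohexylidene]-2,4,6-triisopropylbenzenesulfonohydrazide; 3 N,N-dimethylformamide
Product: 5 6,6-dimethylcyclohex-1-ene-1-carbaldehyde, via 6,6-dimethylcyclohexenyllithium 4 (not isolated)
Conditions: n-BuLi (2.2 equiv), THF, −78 → 0 °C; then 3, −78 °C → rt; H2O
Reagents that add atoms: N,N-dimethylformamide 3, CN(C)C=O
Why: Shapiro reaction, in which double deprotonation (N–H, then the only α-CH2) and loss of sulfinate and N2 should give the vinyllithium regiospecifically, followed by Bouveault-type formylation with DMF.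

Step 3
Reactants: 5 6,6-dimethylcyclohex-1-ene-1-carbaldehyde; 6 methylmagnesium bromide
Product: 8 (E)-[(6S)-2,2,6-trimethylcyclohexylidene]methyl trifluoromethanesulfonate, via bromomagnesium enolate 7 (not isolated)
Conditions: CuBr·SMe2 (5 mol%), 1-[2-(diphenylphosphino)ferrocenyl]ethyldicyclohexylphosphine (Josiphos, 6 mol%, antipode giving the (6S) product), 6 (1.2 equiv), t-BuOMe, −78 °C, slow addition of 5; then PhNTf2, THF/DMPU, −78 °C → rt
Reagents that add atoms: methylmagnesium bromide 6, C[Mg]Br; N-phenylbis(trifluoromethanesulfonimide), O=S(=O)(N(c1ccccc1)S(=O)(=O)C(F)(F)F)C(F)(F)F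
Why: Transmetalation of 6 to the ligated monovalent copper bromide should give a chiral methylcopper–magnesium species that binds the C5'=C6' alkene of 5, adds oxidatively at C5' to a trivalent copper intermediate and reductively eliminates to form the C5'–CH3 bond and the bromomagnesium enolate 7, whose double bond is the exocyclic C6'=C7'; PhNTf2 then sulfonylates the enolate oxygen. The closest known reaction type is the copper/ferrocenyl diphosphine-catalysed enantioselective conjugate addition of Grignard reagents to α,β-unsaturated aldehydes with trapping of the enolate on oxygen, of which an α-branched ring enal is an extension. No ring is closed, ring B being carried intact from 1. The new stereocentre C5' is set by the ligand on copper, which selects the face of the ring alkene that receives the methyl group (catalyst control, since 5 has no stereocentre). The step needs 1,4- over 1,2-addition, which the quaternary C1' next to the formyl-bearing C6', the low temperature and the slow addition of 5 should secure, and it needs the enolate oxygen cis to C5', which should follow from the s-cis conformer of the enal, where the formyl hydrogen and not the oxygen faces the gem-dimethyl group. O- rather than C-sulfonylation and the absence of aldol side reactions should follow from the fully substituted C6', flanked by C1' and C5'.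

Step 4
Reactants: 9 (2E)-3-methylpent-2-en-4-yn-1-ol
Product: 11 (2E,4E)-5-iodo-3-methylpenta-2,4-dien-1-ol, via dienylzirconocene chloride 10 (not isolated)
Conditions: Cp2Zr(H)Cl (2.2 equiv), THF, rt; then I2, 0 °C; H2O
Reagents that add atoms: iodine, II
Why: Hydrozirconation–iodination, in which syn addition of Zr–H to the terminal alkyne (Zr at the terminal carbon) and iodinolysis with retention should fix the (E)-C15'=C14' geometry, the first equivalent of hydride being consumed by the hydroxyl group.

Step 5
Reactants: 11 (2E,4E)-5-iodo-3-methylpenta-2,4-dien-1-ol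
Product: 12 (2E,4E)-5-iodo-3-methylpenta-2,4-dienal
Conditions: MnO2 (activated, excess), CH2Cl2, rt
Reagents that add atoms: none
Why: Allylic oxidation with activated MnO2 should be selective for the primary allylic alcohol and leave the alkenyl iodide and both alkene geometries untouched.

Step 6
Reactants: 12 (2E,4E)-5-iodo-3-methylpenta-2,4-dienal; 13 diethyl [3-(trimethylsilyl)prop-2-yn-1-yl]phosphonate
Product: 15 trimethyl[(3E,5E,7E)-8-iodo-6-methylocta-3,5,7-trien-1-yn-1-yl]silane, via lithiated phosphonate 14 (not isolated)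
Conditions: 13, LiN(SiMe3)2, THF, −78 °C; then 12, −78 → 0 °C; H2O
Reagents that add atoms: none
Why: Horner–Wadsworth–Emmons olefination with a propargylic phosphonate anion should form the C11'=C10' bond with the E geometry typical of stabilised phosphonate carbanions.

Step 7
Reactants: 16 all-trans-retinol
Product: 17 anhydroretinol, (6E)-6-[(2E,4E,6E)-3,7-dimethylnona-2,4,6,8-tetraen-1-ylidene]-1,5,5-trimethylcyclohex-1-ene
Conditions: HCl (cat., anhydrous), EtOH, rt, short contact; then NaHCO3
Reagents that add atoms: none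
Why: Acid-catalysed vinylogous dehydration (retro rearrangement), in which ionisation of the allylic alcohol gives the retinyl cation and loss of the C4 proton should give the fully conjugated retro hexaene with the thermodynamically preferred (6E) exocyclic alkene, the classical preparation of this hydrocarbon.

Step 8
Reactants: 17 anhydroretinol; 15 trimethyl[(3E,5E,7E)-8-iodo-6-methylocta-3,5,7-trien-1-yn-1-yl]silane
Product: 18 trimethyl[(3E,5E,7E,9E,11E,13E,15E,17E)-6,11,15-trimethyl-17-(2,6,6-trimethylcyclohex-2-en-1-ylidene)heptadeca-3,5,7,9,11,13,15-heptaen-1-yn-1-yl]silane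
Conditions: Pd(OAc)2 (10 mol%), n-Bu4NCl, K2CO3, DMF, 35 °C
Reagents that add atoms: none
Why: Mizoroki–Heck reaction under phosphine-free phase-transfer conditions, in which oxidative addition of 15 to zerovalent palladium, insertion of the only monosubstituted alkene (C14=C15H2) with carbon delivered to C15 and syn β-hydride elimination from C15 should give the (E)-C14=C15 bond in conjugation.

Step 9
Reactants: 18 silyl-capped C29 retro polyenyne
Product: 19 (6E)-1,5,5-trimethyl-6-[(2E,4E,6E,8E,10E,12E,14E)-3,7,12-trimethylheptadeca-2,4,6,8,10,12,14-heptaen-16-yn-1-ylidene]cyclohex-1-ene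
Conditions: K2CO3, MeOH/THF, rt
Reagents that add atoms: none
Why: Base-catalysed methanolysis of the alkynyl C–Si bond (protodesilylation) is mild enough that the retro polyene should survive unchanged.

Step 10
Reactants: 19 C29 retro polyenyne; 20 trimethylaluminium; 8 (E)-[(6S)-2,2,6-trimethylcyclohexylidene]methyl trifluoromethanesulfonate
Product: 22 (5'S,6E,6'E)-4,5'-retro-β,β-carotene, via polyenyl dimethylalane 21 (not isolated)
Conditions: 20 (2 equiv), Cp2ZrCl2 (25 mol%), ClCH2CH2Cl, rt; volatiles removed; then 8, Pd2(dba)3 (2.5 mol%), P(2-furyl)3 (10 mol%), ZnCl2 (30 mol%), THF, rt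
Reagents that add atoms: trimethylaluminium 20, C[Al](C)C
Why: Zirconium-catalysed methylalumination (syn addition, aluminium at the terminal carbon) should set the (E)-C9'=C8' alkene, and Negishi coupling of the alkenylalane with the enol triflate under palladium/zinc co-catalysis should form C7'–C8' with retention at both partners, a sequence established for carotenoid polyenynes, without touching C5'.

**Compound list**
1 | 2,2-dimethylcyclohexan-1-one | CC1(C)CCCCC1=O | starting material
2 | N'-[(1E)-2,2-dimethylcyclohexylidene]-2,4,6-triisopropylbenzenesulfonohydrazide | CC1(C)CCCC\C1=N/NS(=O)(=O)c1c(C(C)C)cc(C(C)C)cc1C(C)C | intermediate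
3 | N,N-dimethylformamide | CN(C)C=O | starting material
4 | (6,6-dimethylcyclohex-1-en-1-yl)lithium | [Li]C1=CCCCC1(C)C | intermediate
5 | 6,6-dimethylcyclohex-1-ene-1-carbaldehyde | O=CC1=CCCCC1(C)C | intermediate
6 | methylmagnesium bromide | C[Mg]Br | starting material
7 | bromomagnesium (E)-[(6S)-2,2,6-trimethylcyclohexylidene]methanolate | Br[Mg]O/C=C1\[C@@H](C)CCCC1(C)C | intermediate
8 | (E)-[(6S)-2,2,6-trimethylcyclohexylidene]methyl trifluoromethanesulfonate (oxygen cis to C5') | FC(F)(F)S(=O)(=O)O/C=C1\[C@@H](C)CCCC1(C)C | intermediate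
9 | (2E)-3-methylpent-2-en-4-yn-1-ol | C#C/C(C)=C/CO | starting material
10 | [(1E,3E)-5-{[chlorobis(cyclopentadienyl)zirconio]oxy}-3-methylpenta-1,3-dien-1-yl]chlorobis(cyclopentadienyl)zirconium (cyclopentadienyl rings drawn sigma-bonded) | Cl[Zr](/C=C/C(C)=C/CO[Zr](Cl)(C1C=CC=C1)C1C=CC=C1)(C1C=CC=C1)C1C=CC=C1 | intermediate
11 | (2E,4E)-5-iodo-3-methylpenta-2,4-dien-1-ol | OC/C=C(C)/C=C/I | intermediate
12 | (2E,4E)-5-iodo-3-methylpenta-2,4-dienal | O=C/C=C(C)/C=C/I | intermediate
13 | diethyl [3-(trimethylsilyl)prop-2-yn-1-yl]phosphonate | CCOP(=O)(OCC)CC#C[Si](C)(C)C | starting material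
14 | lithium salt of 13 deprotonated at the P–CH2 carbon | [Li]C(C#C[Si](C)(C)C)P(=O)(OCC)OCC | intermediate
15 | trimethyl[(3E,5E,7E)-8-iodo-6-methylocta-3,5,7-trien-1-yn-1-yl]silane | C[Si](C)(C)C#C/C=C/C=C(C)/C=C/I | intermediate
16 | all-trans-retinol, (2E,4E,6E,8E)-3,7-dimethyl-9-(2,6,6-trimethylcyclohex-1-en-1-yl)nona-2,4,6,8-tetraen-1-ol | OC/C=C(C)/C=C/C=C(C)/C=C/C1=C(C)CCCC1(C)C | starting material
17 | anhydroretinol, (6E)-6-[(2E,4E,6E)-3,7-dimethylnona-2,4,6,8-tetraen-1-ylidene]-1,5,5-trimethylcyclohex-1-ene | CC1=CCCC(C)(C)\C1=C/C=C(C)/C=C/C=C(C)/C=C | intermediate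
18 | trimethyl[(3E,5E,7E,9E,11E,13E,15E,17E)-6,11,15-trimethyl-17-(2,6,6-trimethylcyclohex-2-en-1-ylidene)heptadeca-3,5,7,9,11,13,15-heptaen-1-yn-1-yl]silane | CC1=CCCC(C)(C)\C1=C/C=C(C)/C=C/C=C(C)/C=C/C=C/C(C)=C/C=C/C#C[Si](C)(C)C | intermediate
19 | (6E)-1,5,5-trimethyl-6-[(2E,4E,6E,8E,10E,12E,14E)-3,7,12-trimethylheptadeca-2,4,6,8,10,12,14-heptaen-16-yn-1-ylidene]cyclohex-1-ene | CC1=CCCC(C)(C)\C1=C/C=C(C)/C=C/C=C(C)/C=C/C=C/C(C)=C/C=C/C#C | intermediate
20 | trimethylaluminium | C[Al](C)C | starting material
21 | dimethyl[(1E,3E,5E,7E,9E,11E,13E,15E,17E)-2,6,11,15-tetramethyl-17-(2,6,6-trimethylcyclohex-2-en-1-ylidene)heptadeca-1,3,5,7,9,11,13,15-octaen-1-yl]alumane | CC1=CCCC(C)(C)\C1=C/C=C(C)/C=C/C=C(C)/C=C/C=C/C(C)=C/C=C/C(C)=C/[Al](C)C | intermediate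
22 | (5'S,6E,6'E)-4,5'-retro-β,β-carotene (all chain alkenes E; C8' cis to C5') | CC1=CCCC(C)(C)\C1=C/C=C(C)/C=C/C=C(C)/C=C/C=C/C(C)=C/C=C/C(C)=C/C=C1\[C@@H](C)CCCC1(C)C | target

**Step count:** 10 steps in total.
**Longest linear sequence:** 6 steps (steps 4, 5, 6, 8, 9, 10, from 9).

**Steps most likely to fail**

1. Step 3. Direct 1,2-addition of the Grignard reagent may outrun the copper cycle, facial discrimination may be weak on an α-branched ring enal, or O-sulfonylation of the magnesium enolate may be sluggish. Fallback, from 5 back to 8: condensation of 5 with the tert-butyl tert-leucinate enantiomer appropriate for (S) at C5' gives the aldimine tert-butyl 2-{[(E)-(6,6-dimethylcyclohex-1-en-1-yl)methylidene]amino}-3,3-dimethylbutanoate F1. Chelation-controlled conjugate addition of 6 (THF, −23 °C), a stoichiometric auxiliary method established for cyclohexenecarbaldehyde imines, and mild acid hydrolysis give (6S)-2,2,6-trimethylcyclohexane-1-carbaldehyde F2. KN(SiMe3)2 (THF, −78 °C) gives the potassium (E)-[(6S)-2,2,6-trimethylcyclohexylidene]methanolate F3, which PhNTf2 converts to 8.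

2. Step 10. The retro polyene may isomerise or oligomerise in the Lewis-acidic methylalumination medium, the alkyne may be deprotonated instead of carbometalated, or methyl rather than polyenyl may be transferred to palladium. Fallback, from 19 back to 22: copper-catalysed methylboration of 19 (CuCl, Xantphos, NaOt-Bu, B2pin2, MeI, THF, rt) gives the C30 (E)-alkenyl pinacol boronate F6 (boron on C8', new methyl on C9'). Suzuki–Miyaura coupling of F6 with 8 (Pd(PPh3)4, aq. K3PO4, THF, rt, dark) gives 22.

3. Step 8. The extended π-allylpalladium intermediate may be captured or isomerised before β-hydride elimination, insertion may occur into internal alkenes, or palladium hydride may cause E/Z drift. Fallback, from 15 back to 18: iodine–lithium exchange on 15 (t-BuLi, Et2O, −78 °C) gives [(1E,3E,5E)-3-methyl-8-(trimethylsilyl)octa-1,3,5-trien-7-yn-1-yl]lithium F4. This adds 1,2 to commercial all-trans-retinal to give the C15 carbinol 15-[(1E,3E,5E)-3-methyl-8-(trimethylsilyl)octa-1,3,5-trien-7-yn-1-yl]retinol F5. Brief treatment with catalytic HCl in EtOH, as in step 7, ionises the doubly allylic alcohol and removes the C4 proton, giving 18.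

Further compounds
F1 | step 3 | tert-butyl 2-{[(E)-(6,6-dimethylcyclohex-1-en-1-yl)methylidene]amino}-3,3-dimethylbutanoate (one enantiomer; configuration of the auxiliary not encoded in the SMILES) | CC1(C)CCCC=C1/C=N/C(C(C)(C)C)C(=O)OC(C)(C)C
F2 | step 3 | (6S)-2,2,6-trimethylcyclohexane-1-carbaldehyde (C1 epimers) | O=CC1[C@@H](C)CCCC1(C)C
F3 | step 3 | potassium (E)-[(6S)-2,2,6-trimethylcyclohexylidene]methanolate | [K]O/C=C1\[C@@H](C)CCCC1(C)C
F4 | step 8 | [(1E,3E,5E)-3-methyl-8-(trimethylsilyl)octa-1,3,5-trien-7-yn-1-yl]lithium | [Li]/C=C/C(C)=C/C=C/C#C[Si](C)(C)C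
F5 | step 8 | 15-[(1E,3E,5E)-3-methyl-8-(trimethylsilyl)octa-1,3,5-trien-7-yn-1-yl]retinol (racemic at C15) | CC1=C(/C=C/C(C)=C/C=C/C(C)=C/C(O)/C=C/C(C)=C/C=C/C#C[Si](C)(C)C)C(C)(C)CCC1
F6 | step 10 | 2-[(1E,3E,5E,7E,9E,11E,13E,15E,17E)-2,6,11,15-tetramethyl-17-(2,6,6-trimethylcyclohex-2-en-1-ylidene)heptadeca-1,3,5,7,9,11,13,15-octaen-1-yl]-4,4,5,5-tetramethyl-1,3,2-dioxaborolane | CC1=CCCC(C)(C)\C1=C/C=C(C)/C=C/C=C(C)/C=C/C=C/C(C)=C/C=C/C(C)=C/B1OC(C)(C)C(C)(C)O1
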